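**Retrosynthetic overview**
1. Target 17 ⇐ ester hydrolysis of 16 ⇐ ligand-controlled dearomative C8-prenylation of the aromatic chromene 14; this last C–C bond creates the quaternary centre and turns the benzene ring into the cyclohexadienone.
2. 14 ⇐ reduction and E-selective Wittig olefination of the seven-membered aryl lactone 11, which installs the 2-methyl-enoate arm.
3. Key bond, ArCH2–CH(isopropenyl): the β-carbon of dienal 9 (as its carbene-bound homoenolate) is joined to the exocyclic methylene of ortho-quinone methide 10; both carbons are normally electrophilic, and the step sets the side-chain stereocentre.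
4. 10 ⇐ sulfone 6 ⇐ chromene 3 ⇐ 2,4,6-trihydroxybenzophenone and prenal.
5. Ring order: benzene ring bought; pyran ring (step 1); temporary lactone ring (step 4, opened in step 5); dienone formed by dearomatisation (step 6).

Assumption: the facial sense of the chiral diphosphine (step 6) is assigned by analogy and must be confirmed on the first run; if it is reversed, the commercially available mirror-image ligand is used with nothing else changed. The chiral triazolium salt (step 4) is commercially available as either enantiomer, and its facial sense is to be established on the first run. Descriptors for 16 and 17 refer to the 7-hydroxy-5-oxo tautomer drawn in the target SMILES.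

**Step 1**
Reactants: 1 2,4,6-trihydroxybenzophenone; 2 3-methylbut-2-enal (prenal)
Product: 3 (5,7-dihydroxy-2,2-dimethyl-2H-chromen-6-yl)(phenyl)methanone
Conditions: 2 (1.2 equiv), ethylenediammonium diacetate (20 mol %), toluene, 100 °C
Reagents that add atoms: 3-methylbut-2-enal 2, CC(C)=CC=O
Why: Knoevenagel-type condensation at the free ring carbon followed by oxa-6π-electrocyclisation (formal [3+3] chromene annulation) builds the pyran ring; the 8-benzoyl regioisomer also forms and is removed by chromatography; no stereocentre.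

**Step 2**
Reactants: 3 (5,7-dihydroxy-2,2-dimethyl-2H-chromen-6-yl)(phenyl)methanone; 4 paraformaldehyde; 5 sodium 4-methylbenzenesulfinate
Product: 6 {5,7-dihydroxy-2,2-dimethyl-8-[(4-methylbenzenesulfonyl)methyl]-2H-chromen-6-yl}(phenyl)methanone
Conditions: (CH2O)n (1.5 equiv), TolSO2Na (3 equiv), AcOH–H2O 4:1, 40 °C
Reagents that add atoms: formaldehyde (as paraformaldehyde) 4, C=O; sodium 4-methylbenzenesulfinate 5, [Na+].[O-]S(=O)c1ccc(C)cc1
Why: Three-component Mannich-type sulfonylmethylation: the only free aromatic carbon (C8) is hydroxymethylated, ionises to the quinone methide and is trapped by the soft sulfinate, giving a bench-stable quinone methide precursor; excess sulfinate suppresses the methylene-bridged dimer.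

**Step 3**
Reactants: 7 2-methylprop-2-enal (methacrolein); 8 (triphenylphosphoranylidene)acetaldehyde
Product: 9 (2E)-4-methylpenta-2,4-dienal
Conditions: 7 (3 equiv), toluene, 80 °C, sealed tube; distil
Reagents that add atoms: (triphenylphosphoranylidene)acetaldehyde 8, O=CC=P(c1ccccc1)(c1ccccc1)c1ccccc1
Why: Wittig olefination with the formyl-stabilised ylide gives the (E)-enal, and excess methacrolein prevents a second homologation.

**Step 4 (key step)**
Reactants: 6 {5,7-dihydroxy-2,2-dimethyl-8-[(4-methylbenzenesulfonyl)methyl]-2H-chromen-6-yl}(phenyl)methanone; 9 (2E)-4-methylpenta-2,4-dienal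
Product: 11 7-O-lactone of (3S)-4-(6-benzoyl-5,7-dihydroxy-2,2-dimethyl-2H-chromen-8-yl)-3-(prop-1-en-2-yl)butanoic acid (seven-membered aryl ester ring spanning O7 and C8; 5-OH free), via quinone methide 10 (not isolated)
Conditions: 9 (2 equiv, slow addition), cis-2-(2,4,6-trimethylphenyl)-5a,10b-dihydro-4H,6H-indeno[2,1-b][1,2,4]triazolo[4,3-d][1,4]oxazin-2-ium tetrafluoroborate (15 mol %, the enantiomer that gives (S)-11), Cs2CO3 (2.2 equiv), 4 Å molecular sieves, THF–toluene, −20 °C → rt
Reagents that add atoms: (2E)-4-methylpenta-2,4-dienal 9, C=C(C)/C=C/C=O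
Why: Base expels sulfinate to give quinone methide 10 while the carbene converts the enal into its homoenolate, whose β-carbon adds to the exocyclic methylene of 10 before the O7 phenoxide acylates the acyl azolium and releases the catalyst (carbene-catalysed formal [4+3] annulation of enals with in situ ortho-quinone methides, here extended to a 2,4-dienal and an acylphloroglucinol-type quinone methide); the aminoindanol-derived triazolium shields one face of the homoenolate and so sets the (S) centre, and keeping both phenols as caesium phenoxides removes the proton source that would quench the homoenolate.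

**Step 5**
Reactants: 11 7-O-lactone of (3S)-4-(6-benzoyl-5,7-dihydroxy-2,2-dimethyl-2H-chromen-8-yl)-3-(prop-1-en-2-yl)butanoic acid; 12 methyl 2-(triphenylphosphoranylidene)propanoate
Product: 14 methyl (2E,5R)-6-(6-benzoyl-5,7-dihydroxy-2,2-dimethyl-2H-chromen-8-yl)-2-methyl-5-(prop-1-en-2-yl)hex-2-enoate, via hydroxy aldehyde 13 (not isolated)
Conditions: iBu2AlH (2.2 equiv), CH2Cl2, −78 °C; MeOH, −78 °C; then 12 (3 equiv), → 40 °C; aqueous potassium sodium tartrate work-up
Reagents that add atoms: methyl 2-(triphenylphosphoranylidene)propanoate 12, COC(=O)C(C)=P(c1ccccc1)(c1ccccc1)c1ccccc1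
Why: The aryl lactone is reduced to the lactol level at −78 °C much faster than the hindered, chelated diaryl ketone (the first hydride equivalent is consumed by the 5-OH), and the ring-opened aldehyde 13 undergoes Wittig olefination with the stabilised α-methyl ylide, which gives the (E)-trisubstituted enoate (typically >95:5); the stereocentre is untouched and its descriptor changes from S to R only through CIP priorities.

**Step 6**
Reactants: 14 methyl (2E,5R)-6-(6-benzoyl-5,7-dihydroxy-2,2-dimethyl-2H-chromen-8-yl)-2-methyl-5-(prop-1-en-2-yl)hex-2-enoate; 15 3-methylbut-2-en-1-yl acetate (prenyl acetate)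
Product: 16 methyl (2E,5R)-6-[(8S)-6-benzoyl-7-hydroxy-2,2-dimethyl-8-(3-methylbut-2-en-1-yl)-5-oxo-5,8-dihydro-2H-chromen-8-yl]-2-methyl-5-(prop-1-en-2-yl)hex-2-enoate
Conditions: 15 (1.2 equiv), Pd2(dba)3·CHCl3 (2.5 mol %), N,N'-[(1R,2R)-cyclohexane-1,2-diyl]bis[2-(diphenylphosphanyl)benzamide] (7.5 mol %), Cs2CO3 (1.1 equiv), degassed CH2Cl2, 0 °C → rt
Reagents that add atoms: 3-methylbut-2-en-1-yl acetate 15, CC(=O)OCC=C(C)C
Why: Proposed new method: zerovalent palladium ionises 15 to a cationic (1,1-dimethylallyl)palladium complex held in the chiral pocket of the diphosphine, and the caesium phenoxide of 14 attacks its unsubstituted terminus through C8 (outer-sphere Tsuji–Trost alkylation), which dearomatises the ring to the enolised triketone while the ligand, not the remote side-chain centre, selects the C8 face to give (8S); any O-prenyl ether re-ionises and funnels to the C-alkylated product; the closest known reactions are the palladium-catalysed asymmetric allylic alkylation of prochiral cyclic 1,3-dicarbonyl and oxindole nucleophiles with prenyl electrophiles, the palladium-catalysed intermolecular allylic dearomatisation of phenols and naphthols, and the racemic base-mediated dearomative C-prenylation of acylphloroglucinols.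

**Step 7**
Reactants: 16 methyl (2E,5R)-6-[(8S)-6-benzoyl-7-hydroxy-2,2-dimethyl-8-(3-methylbut-2-en-1-yl)-5-oxo-5,8-dihydro-2H-chromen-8-yl]-2-methyl-5-(prop-1-en-2-yl)hex-2-enoate
Product: 17 (2E,5R)-6-[(8S)-6-benzoyl-7-hydroxy-2,2-dimethyl-8-(3-methylbut-2-en-1-yl)-5-oxo-5,8-dihydro-2H-chromen-8-yl]-2-methyl-5-(prop-1-en-2-yl)hex-2-enoic acid (CNP0333091.1)
Conditions: LiOH·H2O (5 equiv), THF–MeOH–H2O 3:1:1, rt → 40 °C; then 1 M HCl to pH 3–4 at 0 °C, immediate extraction
Reagents that add atoms: lithium hydroxide monohydrate, [Li+].[OH-].O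
Why: Saponification: the β-triketone sits as its delocalised enolate and resists hydroxide (no retro-Claisen), neither stereocentre is epimerisable, the (E)-enoate is retained, and the mild cold acidification avoids acid-catalysed cyclisation of the prenyl group onto the enol.

**Compound list**
1 | 2,4,6-trihydroxybenzophenone | O=C(c1ccccc1)c1c(O)cc(O)cc1O | starting material
2 | 3-methylbut-2-enal (prenal) | CC(C)=CC=O | starting material
3 | (5,7-dihydroxy-2,2-dimethyl-2H-chromen-6-yl)(phenyl)methanone | CC1(C)C=Cc2c(O)c(C(=O)c3ccccc3)c(O)cc2O1 | intermediate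
4 | paraformaldehyde (formaldehyde) | C=O | starting material
5 | sodium 4-methylbenzenesulfinate | [Na+].[O-]S(=O)c1ccc(C)cc1 | starting material
6 | {5,7-dihydroxy-2,2-dimethyl-8-[(4-methylbenzenesulfonyl)methyl]-2H-chromen-6-yl}(phenyl)methanone | CC1(C)C=Cc2c(O)c(C(=O)c3ccccc3)c(O)c(CS(=O)(=O)c3ccc(C)cc3)c2O1 | intermediate
7 | 2-methylprop-2-enal (methacrolein) | C=C(C)C=O | starting material
8 | (triphenylphosphoranylidene)acetaldehyde | O=CC=P(c1ccccc1)(c1ccccc1)c1ccccc1 | starting material
9 | (2E)-4-methylpenta-2,4-dienal | C=C(C)/C=C/C=O | intermediate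
10 | 6-benzoyl-5-hydroxy-2,2-dimethyl-8-methylidene-2H-chromen-7(8H)-one (ortho-quinone methide, present as its caesium salt) | C=C1C(=O)C(C(=O)c2ccccc2)=C(O)C2=C1OC(C)(C)C=C2 | intermediate
11 | 7-O-lactone of (3S)-4-(6-benzoyl-5,7-dihydroxy-2,2-dimethyl-2H-chromen-8-yl)-3-(prop-1-en-2-yl)butanoic acid | CC1(C)C=Cc2c(O)c(C(=O)c3ccccc3)c3OC(=O)C[C@@H](C(C)=C)Cc3c2O1 | intermediate
12 | methyl 2-(triphenylphosphoranylidene)propanoate | COC(=O)C(C)=P(c1ccccc1)(c1ccccc1)c1ccccc1 | starting material
13 | (3S)-4-(6-benzoyl-5,7-dihydroxy-2,2-dimethyl-2H-chromen-8-yl)-3-(prop-1-en-2-yl)butanal (in equilibrium with its seven-membered lactol) | CC1(C)C=Cc2c(O)c(C(=O)c3ccccc3)c(O)c(C[C@@H](CC=O)C(C)=C)c2O1 | intermediate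
14 | methyl (2E,5R)-6-(6-benzoyl-5,7-dihydroxy-2,2-dimethyl-2H-chromen-8-yl)-2-methyl-5-(prop-1-en-2-yl)hex-2-enoate | C=C(C)[C@H](C/C=C(\C)C(=O)OC)Cc1c(O)c(C(=O)c2ccccc2)c(O)c2C=CC(C)(C)Oc12 | intermediate
15 | 3-methylbut-2-en-1-yl acetate (prenyl acetate) | CC(=O)OCC=C(C)C | starting material
16 | methyl (2E,5R)-6-[(8S)-6-benzoyl-7-hydroxy-2,2-dimethyl-8-(3-methylbut-2-en-1-yl)-5-oxo-5,8-dihydro-2H-chromen-8-yl]-2-methyl-5-(prop-1-en-2-yl)hex-2-enoate | C=C(C)[C@H](C/C=C(\C)C(=O)OC)C[C@@]1(CC=C(C)C)C(O)=C(C(=O)c2ccccc2)C(=O)C2=C1OC(C)(C)C=C2 | intermediate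
17 | (2E,5R)-6-[(8S)-6-benzoyl-7-hydroxy-2,2-dimethyl-8-(3-methylbut-2-en-1-yl)-5-oxo-5,8-dihydro-2H-chromen-8-yl]-2-methyl-5-(prop-1-en-2-yl)hex-2-enoic acid | C=C(C)[C@H](C/C=C(\C)C(=O)O)C[C@@]1(CC=C(C)C)C(O)=C(C(=O)c2ccccc2)C(=O)C2=C1OC(C)(C)C=C2 | target

**Totals**
Total step count: 7. Longest linear sequence: 6 (steps 1, 2, 4, 5, 6, 7 from compound 1).

**Three steps most likely to fail**

Step 4 is the riskiest. The free, acidic phenols may protonate the homoenolate (giving redox esterification), quinone methide 10 may oligomerise or add the carbene, and the dienal may react through its δ-carbon. The fallback sets out from 6 and masks both phenols (TBSOTf, 2,6-lutidine, CH2Cl2) to give {5,7-bis[(tert-butyldimethylsilyl)oxy]-2,2-dimethyl-8-[(4-methylbenzenesulfonyl)methyl]-2H-chromen-6-yl}(phenyl)methanone F1. The same carbene annulation with 9 is then run under fluoride triggering (CsF, 18-crown-6, THF, −20 °C) instead of base triggering. Desilylation releases the quinone methide slowly with no acidic proton present during C–C bond formation, and the lower temperature also favours β-attack. Loss of the second silyl group and lactonisation in the same flask return the route at 11.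

Step 5 may over-reduce the aryl ester to the primary alcohol or touch the benzoyl ketone. The fallback sets out from 11 and opens the activated aryl lactone with ethanethiol (EtSH, Et3N, CH2Cl2) to give S-ethyl (3S)-4-(6-benzoyl-5,7-dihydroxy-2,2-dimethyl-2H-chromen-8-yl)-3-(prop-1-en-2-yl)butanethioate F2. Fukuyama reduction of the thioester (Et3SiH, Pd on CaCO3 poisoned with lead, acetone, rt) leaves the ketone and the alkenes alone and returns the route at aldehyde 13, which is treated with 12 as in step 5.

Step 6 may give poor facial control at C8, slow ionisation of prenyl acetate, or reverse-prenyl and O-prenyl by-products. The fallback sets out from 14 and gives up catalyst control: uncatalysed dearomative C-alkylation with prenyl bromide (LiHMDS, THF, −78 → 0 °C) gives 16 together with its C8 epimer, methyl (2E,5R)-6-[(8R)-6-benzoyl-7-hydroxy-2,2-dimethyl-8-(3-methylbut-2-en-1-yl)-5-oxo-5,8-dihydro-2H-chromen-8-yl]-2-methyl-5-(prop-1-en-2-yl)hex-2-enoate F3. Because the side-chain centre is already fixed, the two are diastereomers and are separated by preparative HPLC, and the route returns at 16.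

**Further compounds**
F1 | step 4 | {5,7-bis[(tert-butyldimethylsilyl)oxy]-2,2-dimethyl-8-[(4-methylbenzenesulfonyl)methyl]-2H-chromen-6-yl}(phenyl)methanone | CC1(C)C=Cc2c(O[Si](C)(C)C(C)(C)C)c(C(=O)c3ccccc3)c(O[Si](C)(C)C(C)(C)C)c(CS(=O)(=O)c3ccc(C)cc3)c2O1
F2 | step 5 | S-ethyl (3S)-4-(6-benzoyl-5,7-dihydroxy-2,2-dimethyl-2H-chromen-8-yl)-3-(prop-1-en-2-yl)butanethioate | CCSC(=O)C[C@@H](C(C)=C)Cc1c(O)c(C(=O)c2ccccc2)c(O)c2C=CC(C)(C)Oc12
F3 | step 6 | methyl (2E,5R)-6-[(8R)-6-benzoyl-7-hydroxy-2,2-dimethyl-8-(3-methylbut-2-en-1-yl)-5-oxo-5,8-dihydro-2H-chromen-8-yl]-2-methyl-5-(prop-1-en-2-yl)hex-2-enoate | C=C(C)[C@H](C/C=C(\C)C(=O)OC)C[C@]1(CC=C(C)C)C(O)=C(C(=O)c2ccccc2)C(=O)C2=C1OC(C)(C)C=C2
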